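**Retrosynthetic overview**
- Last bond made: C14–C15, by an electroreductive Ni/Cr alkenylation of a C14 α-hydroxy aldehyde with an (E)-iodomethylene butenolide; this sets C14 and keeps the E alkene.
- The aldehyde comes from a vinyl carbinol; its 8α-OH/8β-CH3 center comes from radical Markovnikov hydration of an exocyclic C8 methylene.
- That seco-diene comes from ozonolytic opening of ring C of a tricyclic resin-acid enone, after axial methyl addition (sets C13), followed by double methylenation.
- Rings A and B with C4, C5, C9 and C10 are bought in a rosin acid; no carbocycle is built, ring C is cut open.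
- The only ring formed is the butenolide, by iodolactonisation of a (Z)-enynoic acid, before the coupling.

Assumption: neoabietic acid (a commercial pine-rosin resin acid, natural series) is taken as the cheap chiral starting material; the target is read as 4R,5R,8R,9R,10S,13S,14S with an (E)-ylidene butenolide (labdane/podocarpane numbering: C18 = 4α-CO2H, C17 = C8 methyl, C16 = C13 methyl).

**Step 1**
Reactants: 1 neoabietic acid
Product: 2 13-oxopodocarp-8(14)-en-18-oic acid
Conditions: O3 (1.0 equiv, Sudan Red 7B end point), pyridine (3 equiv), CH2Cl2, −78 °C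
Reagents that add atoms: ozone (O=[O+][O-])
Why: Criegee ozonolysis with pyridine-mediated reductive breakdown; the electron-rich tetrasubstituted exocyclic C13=C15 bond reacts first and the enone C=C that results is deactivated, so one equivalent removes only acetone and no stereocenter is touched.

**Step 2**
Reactants: 2 13-oxopodocarp-8(14)-en-18-oic acid
Product: 3 (13S)-13-hydroxy-13-methylpodocarp-8(14)-en-18-oic acid
Conditions: MeLi (3.2 equiv), THF, −78 °C; then H2O, aq. NaH2PO4 (pH 5), 0 °C
Reagents that add atoms: methyllithium ([Li]C)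
Why: 1,2-addition of methyllithium to the cyclohexenone (the lithium carboxylate is inert at −78 °C); axial attack on the half-chair enone from the β face (anti to the axial C12–H, only H-11β syn-axial) puts CH3 13β and OH 13α (13S) under control of the bought ring-fusion centers.

**Step 3**
Reactants: 3 (13S)-13-hydroxy-13-methylpodocarp-8(14)-en-18-oic acid
Product: 4 (13S)-13-hydroxy-8,14-dioxo-15,17-dinorlabdan-18-oic acid
Conditions: O3, pyridine (3 equiv), CH2Cl2, −78 °C
Reagents that add atoms: ozone (O=[O+][O-])
Why: Criegee ozonolysis of the only alkene (C8=C14) opens ring C to the 8-ketone and the C14 aldehyde; C13 is quaternary and cannot epimerise.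

**Step 4**
Reactants: 4 (13S)-13-hydroxy-8,14-dioxo-15,17-dinorlabdan-18-oic acid
Product: 6 (13S)-13-hydroxylabda-8(17),14-dien-18-oic acid, via vinyl ketone 5 (not isolated)
Conditions: Ph3PCH3Br (8 equiv), KOtBu (7.5 equiv), THF, −78 → 0 °C, then 65 °C; aq. NaH2PO4
Reagents that add atoms: methyltriphenylphosphonium bromide (C[P+](c1ccccc1)(c1ccccc1)c1ccccc1.[Br-])
Why: Double Wittig methylenation; the aldehyde reacts cold, the hindered 8-ketone on heating, the excess ylide covers CO2H and OH, and C9 keeps its stable equatorial side chain.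

**Step 5**
Reactants: 6 (13S)-13-hydroxylabda-8(17),14-dien-18-oic acid
Product: 7 (13S)-8α,13-dihydroxylabd-14-en-18-oic acid
Conditions: Co(acac)2 (20 mol %), PhSiH3 (2.5 equiv), O2 (1 atm), THF/iPrOH, 0 °C → rt
Reagents that add atoms: dioxygen (O=O)
Why: Mukaiyama hydration (hydrogen-atom transfer from the Co(acac)2/PhSiH3 system, then O2 capture); the 1,1-disubstituted alkene gives the tertiary C8 radical much faster than the hindered vinyl carbinol reacts, O2 is taken up on the α face because the axial β face is blocked by the syn-axial C10 methyl (8α-OH, 8β-CH3, 8R), and the radical path avoids the 8,13-ether that cationic hydration would give.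

**Step 6**
Reactants: 7 (13S)-8α,13-dihydroxylabd-14-en-18-oic acid
Product: 8 (13S)-8α,13-dihydroxy-14-oxo-15-norlabdan-18-oic acid
Conditions: O3, pyridine (3 equiv), CH2Cl2, −78 °C; used crude
Reagents that add atoms: ozone (O=[O+][O-])
Why: Criegee ozonolysis of the vinyl group gives the α-hydroxy aldehyde, which has no α-hydrogen and so cannot enolise or epimerise.

**Step 7**
Reactants: 9 (Z)-3-methylpent-2-en-4-yn-1-ol
Product: 10 (Z)-3-methylpent-2-en-4-ynoic acid
Conditions: CrO3, H2SO4, acetone/H2O, 0 °C
Reagents that add atoms: water (O)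
Why: Jones oxidation of the primary allylic alcohol through the aldehyde hydrate; it is fast enough at 0 °C to keep the Z geometry that lactonisation needs.

**Step 8**
Reactants: 10 (Z)-3-methylpent-2-en-4-ynoic acid
Product: 11 (E)-5-(iodomethylene)-4-methylfuran-2(5H)-one
Conditions: I2 (3 equiv), NaHCO3 (3 equiv), MeCN, rt, dark
Reagents that add atoms: iodine (II)
Why: Iodolactonisation; anti addition of carboxylate oxygen and iodine across the terminal alkyne in the 5-exo-dig mode gives the E iodoalkylidene butenolide (I trans to the ring oxygen).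

**Step 9**
Reactants: 8 (13S)-8α,13-dihydroxy-14-oxo-15-norlabdan-18-oic acid and 11 (E)-5-(iodomethylene)-4-methylfuran-2(5H)-one
Product: 14 target acid CNP0316014.1, via trimethylsilyl ester 12 (not isolated), via bis-silylated adduct 13 (not isolated)
Conditions: BSA (1.0 equiv), DMF/THF 1:3, rt; then 11 (1.5 equiv), CrCl2 (20 mol %), NiCl2·glyme (5 mol %), TMSCl (2 equiv), LiCl (0.2 M), Al anode, Ni-foam cathode, undivided cell, 4 mA (2.5 F/mol), rt, dark; then aq. citric acid, THF, 0 °C
Reagents that add atoms: none
Why: Proposed new method: an electroreductive Ni/Cr alkenylation (Nozaki–Hiyama–Kishi type) using a β-acyloxyalkenyl iodide and a free α-hydroxy aldehyde, a pairing not yet shown. Zerovalent nickel inserts into the C–I bond with retention and hands the alkenyl to chromium, which the cathode returns from the trivalent to the divalent state; the alkenyl–CrCl2 bond should be covalent enough not to expel the trans lactone carboxylate (ring-opening β-elimination); addition is expected through a five-membered chelate of the free 13-OH and the carbonyl oxygen, with the C12 face screened by the chain carrying the 8α-OH, so the alkenyl arrives on the methyl face (Cram-chelate sense, 14S) with the E geometry kept. The closest known reactions are the electrochemical Nozaki–Hiyama–Kishi coupling of simple alkenyl halides and palladium couplings of (E)-5-(halomethylene)furanones.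

**Compound list**
1 | neoabietic acid, abieta-8(14),13(15)-dien-18-oic acid (4α-CO2H, 4β-CH3, 5α-H, 9α-H, 10β-CH3) | CC(C)=C1CC[C@@H]2[C@@]3(C)CCC[C@@](C)(C(=O)O)[C@@H]3CCC2=C1 | starting material
2 | 13-oxopodocarp-8(14)-en-18-oic acid (ring-C enone, ring-fusion centers as in 1) | O=C1CC[C@@H]2[C@@]3(C)CCC[C@@](C)(C(=O)O)[C@@H]3CCC2=C1 | intermediate
3 | (13S)-13-hydroxy-13-methylpodocarp-8(14)-en-18-oic acid (13α-OH, 13β-CH3) | C[C@]1(O)CC[C@@H]2[C@@]3(C)CCC[C@@](C)(C(=O)O)[C@@H]3CCC2=C1 | intermediate
4 | (13S)-13-hydroxy-8,14-dioxo-15,17-dinorlabdan-18-oic acid (8-ketone, C14 aldehyde; open form of its bicyclic lactol) | O=C[C@@](C)(O)CC[C@@H]1[C@@]2(C)CCC[C@@](C)(C(=O)O)[C@@H]2CCC1=O | intermediate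
5 | (13S)-13-hydroxy-8-oxo-17-norlabd-14-en-18-oic acid (vinyl ketone) | C=C[C@@](C)(O)CC[C@@H]1[C@@]2(C)CCC[C@@](C)(C(=O)O)[C@@H]2CCC1=O | intermediate
6 | (13S)-13-hydroxylabda-8(17),14-dien-18-oic acid | C=C[C@@](C)(O)CC[C@@H]1[C@@]2(C)CCC[C@@](C)(C(=O)O)[C@@H]2CCC1=C | intermediate
7 | (13S)-8α,13-dihydroxylabd-14-en-18-oic acid (8R, 8β-CH3) | C=C[C@@](C)(O)CC[C@@H]1[C@@]2(C)CCC[C@@](C)(C(=O)O)[C@@H]2CC[C@@]1(C)O | intermediate
8 | (13S)-8α,13-dihydroxy-14-oxo-15-norlabdan-18-oic acid (C14 aldehyde) | O=C[C@@](C)(O)CC[C@@H]1[C@@]2(C)CCC[C@@](C)(C(=O)O)[C@@H]2CC[C@@]1(C)O | intermediate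
9 | (Z)-3-methylpent-2-en-4-yn-1-ol | C#C/C(C)=C\CO | starting material
10 | (Z)-3-methylpent-2-en-4-ynoic acid | C#C/C(C)=C\C(=O)O | intermediate
11 | (E)-5-(iodomethylene)-4-methylfuran-2(5H)-one (I trans to ring O) | CC1=CC(=O)O/C1=C/I | intermediate
12 | trimethylsilyl ester of 8 | O=C[C@@](C)(O)CC[C@@H]1[C@@]2(C)CCC[C@@](C)(C(=O)O[Si](C)(C)C)[C@@H]2CC[C@@]1(C)O | intermediate
13 | 14-O-trimethylsilyl ether, trimethylsilyl ester of 14 | CC1=CC(=O)O/C1=C/[C@H](O[Si](C)(C)C)[C@@](C)(O)CC[C@@H]1[C@@]2(C)CCC[C@@](C)(C(=O)O[Si](C)(C)C)[C@@H]2CC[C@@]1(C)O | intermediate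
14 | CNP0316014.1: (4R,5R,8R,9R,10S,13S,14S)-8α,13,14-trihydroxy 18-acid whose C14 carries the (E)-(3-methyl-5-oxofuran-2(5H)-ylidene)methyl group (C14 trans to ring O) | CC1=CC(=O)O/C1=C/[C@H](O)[C@@](C)(O)CC[C@@H]1[C@@]2(C)CCC[C@@](C)(C(=O)O)[C@@H]2CC[C@@]1(C)O | target

**Step count and risks**
Total steps: 9. Longest linear sequence: 7 (steps 1–6 and 9).

Step 9 (the new coupling) is the most likely to fail. The alkenyl metal may ring-open by β-elimination, Lewis acids may trigger α-ketol rearrangement of 8, and C14 control rests on methyl versus CH2 discrimination in the chelate. I expect only a modest 14S:14R ratio, roughly 3–5:1, with the epimers separated by chromatography. Fallback with known chemistry, setting out from 8 and acid 10: the dilithio derivative of 10 (LiN(iPr)2, THF, −78 °C, excess to cover the acidic protons of 8) adds to the aldehyde under lithium chelation to give the (13S,14S)-propargylic alcohol enynoic diacid F1. AgNO3 (10 mol %, acetone, rt) then closes it by anti 5-exo-dig lactonisation to the Z-ylidene isomer of the target F2. Irradiation (350 nm, MeCN) equilibrates the alkene; the E isomer is separated and the Z isomer recycled. This comes back to the route at 14.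

Step 5 (hydration) may also hydrate the vinyl group or give some 8β-OH epimer. Fallback setting out from 6: mCPBA (1.05 equiv, NaHCO3, CH2Cl2, 0 °C) epoxidises the more nucleophilic exocyclic alkene from the open α face to give the (13S)-8α,17-epoxy-13-hydroxylabd-14-en-18-oic acid F3. LiBHEt3 (THF, 0 °C) opens it at the primary carbon. This comes back to the route at 7.

Step 4 (double methylenation) exposes a keto-aldehyde to hot base, with risk of aldol or α-ketol side reactions and incomplete reaction of the hindered ketone. Fallback setting out from 4: treat with the ylide at −78 °C only, so that just the aldehyde reacts, and isolate vinyl ketone 5 (stored as its cyclic hemiketal). Then methylenate the ketone with the non-basic Takai–Lombardo reagent (CH2Br2, Zn, TiCl4, THF/CH2Cl2, 0 °C → rt). This comes back to the route at 6 and makes no compound outside the list (F0).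

**Further compounds**
F1 | step 9 | (2Z,6S,7S)-6,7-dihydroxy-3,7-dimethylnon-2-en-4-ynoic acid carrying at C9 the 8α-hydroxy-18-carboxy decalin of 8 (propargylic alcohol enynoic diacid) | OC(=O)/C=C(C)\C#C[C@H](O)[C@@](C)(O)CC[C@@H]1[C@@]2(C)CCC[C@@](C)(C(=O)O)[C@@H]2CC[C@@]1(C)O
F2 | step 9 | Z-ylidene isomer of 14 (C14 cis to ring O) | CC1=CC(=O)O\C1=C/[C@H](O)[C@@](C)(O)CC[C@@H]1[C@@]2(C)CCC[C@@](C)(C(=O)O)[C@@H]2CC[C@@]1(C)O
F3 | step 5 | (13S)-8α,17-epoxy-13-hydroxylabd-14-en-18-oic acid | C=C[C@@](C)(O)CC[C@@H]1[C@@]2(C)CCC[C@@](C)(C(=O)O)[C@@H]2CC[C@]13CO3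
F0 | step 4 | none | none
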